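The route opens the methyl-free ring of the naphthalene at C1'–C2' and C3'–C4'. That ring invites the cut. Its two benzylic carbons carry all the substituents (C1' the isoquinoline C5, C4' a methoxy group) and C2'/C3' are bare CH, which reads as an o-quinodimethane plus an acetylene equivalent. The precursor is a diaryl ketone with an ortho CH2OMe group on the benzoyl ring and the N-Boc (S)-6,8-dimethoxy-3-methyltetrahydroisoquinolin-5-yl group as second aryl. Light turns it into a hydroxy-o-quinodimethane, which adds (E)-1,2-bis(phenylsulfonyl)ethene, giving two C–C bonds and the carbocycle in one operation. The crowded biaryl bond is never made by coupling; it enters as aryl–C(=O). Reductive desulfonylation and acid finish.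

Key step: step 10

Remark (locants): primed locants count the naphthalene from the carbon bonded to isoquinoline C5, so C1' bears the aryl group, C4' and C5' bear OMe, and C7' bears Me.

Remark (assumption): the target string fixes only C3 (S); the hindered C5–C1' axis is left undefined, so both atropo-diastereomers match the drawing, both are expected to form, and they can be separated by chromatography if one is wanted.

Remark (dienophile): a vinyl mono-sulfone was set aside because its adduct has no acidified hydrogen on the C3' side of the sulfonyl carbon. Base would instead trigger retro-addition of the β-hydroxy sulfone or, in the other regioisomer, E1cB loss of the C4' methoxide, and acid would expel methanol rather than sulfinate. The vicinal bis-sulfone leaves by electron transfer whatever its stereochemistry, has no regioisomers, and keeps the C4' methoxy group.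

**Step 1**
Reactants: 1 3-methoxy-5-methylbenzoic acid
Product: 3 N,N-diethyl-3-methoxy-5-methylbenzamide, via acid chloride 2 (not isolated)
Conditions: SOCl2, cat. DMF, toluene, 70 °C; evaporate; Et2NH (2.5 equiv), CH2Cl2, 0 °C → rt
Reagents that add atoms: diethylamine CCNCC
Why: Acid chloride formation followed by aminolysis (amide synthesis) is routine and installs the directing group needed in step 2.

**Step 2**
Reactants: 3 N,N-diethyl-3-methoxy-5-methylbenzamide
Product: 5 N,N-diethyl-3-methoxy-2-(methoxymethyl)-5-methylbenzamide, via 2-lithio benzamide 4 (not isolated)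
Conditions: s-BuLi, TMEDA, THF, −78 °C; then MeOCH2Cl, −78 °C → rt
Reagents that add atoms: chloromethyl methyl ether COCCl
Why: In this directed ortho-metalation the amide and the methoxy group cooperate to place lithium on the carbon between them, and SN2 alkylation by the very reactive α-chloro ether installs the CH2OMe group in its final form.

**Step 3**
Reactants: 5 N,N-diethyl-3-methoxy-2-(methoxymethyl)-5-methylbenzamide
Product: 7 3-methoxy-2-(methoxymethyl)-5-methylbenzaldehyde, via zirconium hemiaminal 6 (not isolated)
Conditions: Cp2Zr(H)Cl (1.6 equiv), THF, rt; H2O/silica gel work-up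
Reagents that add atoms: none
Why: Hydrozirconation of the tertiary amide with Cp2Zr(H)Cl stops at an O-zirconated hemiaminal that releases the aldehyde only on work-up, so over-reduction is avoided and the benzylic ether is untouched.

**Step 4**
Reactants: 8 1-bromo-3,5-dimethoxybenzene; 9 tert-butyl (S)-4-methyl-1,2,3-oxathiazolidine-3-carboxylate 2,2-dioxide (commercial cyclic sulfamidate of N-Boc-L-alaninol)
Product: 12 tert-butyl (S)-[1-(3,5-dimethoxyphenyl)propan-2-yl]carbamate, via arylmagnesium bromide 10 (not isolated), via N-sulfamate salt 11 (not isolated)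
Conditions: 8, Mg, THF, reflux; then CuCl (10 mol %), 9, THF, −30 °C → rt; then 10 % aq citric acid, rt
Reagents that add atoms: none
Why: The copper-catalysed SN2 opening of the cyclic sulfamidate by the Grignard reagent occurs at the primary CH2–O carbon, so the chiral-pool stereocentre (the future C3, S) is not touched, and mild acid then hydrolyses the N-sulfamate but not the Boc group.

**Step 5**
Reactants: 12 tert-butyl (S)-[1-(3,5-dimethoxyphenyl)propan-2-yl]carbamate
Product: 14 (S)-6,8-dimethoxy-3-methyl-1,2,3,4-tetrahydroisoquinoline, via primary ammonium chloride 13 (not isolated)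
Conditions: 4 M HCl in dioxane, rt; evaporate; 37 % aq HCHO (1.1 equiv), dilute aq HCl–MeOH, 50 °C; aq NaOH work-up
Reagents that add atoms: formaldehyde C=O
Why: After carbamate acidolysis, the Pictet–Spengler cyclisation sends the formaldehyde iminium ion to a ring position ortho to one and para to the other methoxy group (the two candidates are equivalent by symmetry), and C3 takes no part.

**Step 6**
Reactants: 14 (S)-6,8-dimethoxy-3-methyl-1,2,3,4-tetrahydroisoquinoline
Product: 15 tert-butyl (S)-6,8-dimethoxy-3-methyl-3,4-dihydroisoquinoline-2(1H)-carboxylate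
Conditions: Boc2O, Et3N, CH2Cl2, rt
Reagents that add atoms: di-tert-butyl dicarbonate CC(C)(C)OC(=O)OC(=O)OC(C)(C)C
Why: N-Acylation to the carbamate is routine and masks the amine lone pair before halogenation, lithiation and irradiation.

**Step 7**
Reactants: 15 tert-butyl (S)-6,8-dimethoxy-3-methyl-3,4-dihydroisoquinoline-2(1H)-carboxylate
Product: 16 tert-butyl (S)-5-bromo-6,8-dimethoxy-3-methyl-3,4-dihydroisoquinoline-2(1H)-carboxylate
Conditions: NBS (1.0 equiv), MeCN, −20 → 0 °C, dark
Reagents that add atoms: N-bromosuccinimide O=C1CCC(=O)N1Br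
Why: Electrophilic aromatic bromination should go to C5, para to the 8-methoxy and ortho to the 6-methoxy group, because C7 is shielded between two methoxy groups and one equivalent at low temperature prevents a second bromination.

**Step 8**
Reactants: 16 tert-butyl (S)-5-bromo-6,8-dimethoxy-3-methyl-3,4-dihydroisoquinoline-2(1H)-carboxylate; 7 3-methoxy-2-(methoxymethyl)-5-methylbenzaldehyde
Product: 18 tert-butyl (3S)-5-{hydroxy[3-methoxy-2-(methoxymethyl)-5-methylphenyl]methyl}-6,8-dimethoxy-3-methyl-3,4-dihydroisoquinoline-2(1H)-carboxylate (both carbinol epimers), via 5-lithio isoquinoline 17 (not isolated)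
Conditions: 16, n-BuLi (1.05 equiv), THF, −78 °C; then 7, −78 → −20 °C; aq NH4Cl
Reagents that add atoms: none
Why: Bromine–lithium exchange at −78 °C outruns attack on the carbamate and deprotonation at C1, 1,2-addition of the aryllithium to an aldehyde tolerates the two ortho substituents better than acyl transfer would, and the carbinol centre forms unselectively but is erased in step 9.

**Step 9**
Reactants: 18 diaryl carbinol
Product: 19 tert-butyl (S)-6,8-dimethoxy-5-[3-methoxy-2-(methoxymethyl)-5-methylbenzoyl]-3-methyl-3,4-dihydroisoquinoline-2(1H)-carboxylate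
Conditions: Dess–Martin periodinane, CH2Cl2, rt
Reagents that add atoms: none
Why: Dess–Martin oxidation of a secondary diaryl carbinol is mild enough for the Boc group, the benzylic ether and the electron-rich rings, and it cannot over-oxidise.

**Step 10**
Reactants: 19 diaryl ketone; 20 (E)-1,2-bis(phenylsulfonyl)ethene
Product: 22 tetralol cycloadduct tert-butyl (3S)-5-[1-hydroxy-4,5-dimethoxy-7-methyl-2,3-bis(phenylsulfonyl)-1,2,3,4-tetrahydronaphthalen-1-yl]-6,8-dimethoxy-3-methyl-3,4-dihydroisoquinoline-2(1H)-carboxylate (mixture at C1'–C4'; sulfonyl groups trans), via hydroxy-o-quinodimethane 21 (not isolated)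
Conditions: hν (365 nm LED), Ti(OiPr)4 (2 equiv), 20 (2 equiv), degassed CH2Cl2, 20 °C; aq NaHCO3 work-up
Reagents that add atoms: none
Why: Light of 365 nm populates the n,π* triplet of 19, whose oxygen takes a hydrogen atom from the ortho CH2OMe group in a 1,5-transfer through a six-membered transition state; the biradical relaxes to hydroxy-o-quinodimethane 21, which Ti(OiPr)4 captures as a longer-lived titanium dienolate. The closest known chemistry is the titanium-assisted photoenolization/Diels–Alder reaction of ortho-alkyl benzophenones with electron-poor alkenes, and 20 is a standard, highly reactive acetylene equivalent for [4+2] cycloadditions. The single new ring, a six-membered carbocycle, closes by an intermolecular suprafacial [4+2] cycloaddition that makes C1'–C2' and C3'–C4' in the same event. C1', C2', C3' and C4' become stereocentres, of which only the trans C2'/C3' relation is dictated (by the E alkene); no further control is sought because all four are flattened in steps 11 and 12, the symmetrical dienophile excludes regioisomers, and C3 is a spectator. What the step needs is site-selective hydrogen abstraction (CH2OMe rather than C4–H2, C3–H or the 6-OMe group) that outruns charge-transfer decay: the doubly ortho-substituted isoquinoline ring is twisted out of the carbonyl plane so that its hydrogens lie off the axis of the oxygen n orbital, the benzylic α-alkoxy C–H is the weakest and most hydridic one, a dienol formed through C4 would have a hindered trisubstituted terminus and can revert to 19, and the Boc group takes the nitrogen lone pair out of play as an electron donor.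

**Step 11**
Reactants: 22 tetralol cycloadduct
Product: 23 tert-butyl (3S)-5-(1-hydroxy-4,5-dimethoxy-7-methyl-1,4-dihydronaphthalen-1-yl)-6,8-dimethoxy-3-methyl-3,4-dihydroisoquinoline-2(1H)-carboxylate (mixture at C1'/C4')
Conditions: 6 % Na(Hg), NaH2PO4, MeOH–THF, −20 → 0 °C
Reagents that add atoms: none
Why: In this reductive elimination of a vicinal bis-sulfone, electron transfer breaks one C–S bond and the β-sulfonyl radical or anion expels benzenesulfinate, a far better leaving group than the neighbouring hydroxide or methoxide, so every stereoisomer of 22 converges on the C2'=C3' alkene.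

**Step 12**
Reactants: 23 1,4-dihydronaphthalen-1-ol
Product: 25 (S)-5-(4,5-dimethoxy-7-methylnaphthalen-1-yl)-6,8-dimethoxy-3-methyl-1,2,3,4-tetrahydroisoquinoline (target CNP0236045.1), via N-Boc naphthylisoquinoline 24 (not isolated)
Conditions: 4 M HCl in dioxane, CH2Cl2, 0 °C → rt; aq NaOH work-up
Reagents that add atoms: none
Why: Acid ionises the tertiary, doubly benzylic and allylic C1'–OH and loss of H4' aromatises the ring (E1 dehydration), the C4' methoxy group stays because C1' has no hydrogen that would allow an aromatising loss of methanol, the same acid cleaves the Boc group, and C3 is unaffected.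

**Compound list**

1 | 3-methoxy-5-methylbenzoic acid | COc1cc(C)cc(C(=O)O)c1 | starting material
2 | 3-methoxy-5-methylbenzoyl chloride | COc1cc(C)cc(C(=O)Cl)c1 | intermediate
3 | N,N-diethyl-3-methoxy-5-methylbenzamide | CCN(CC)C(=O)c1cc(C)cc(OC)c1 | intermediate
4 | N,N-diethyl-2-lithio-3-methoxy-5-methylbenzamide | CCN(CC)C(=O)c1cc(C)cc(OC)c1[Li] | intermediate
5 | N,N-diethyl-3-methoxy-2-(methoxymethyl)-5-methylbenzamide | CCN(CC)C(=O)c1cc(C)cc(OC)c1COC | intermediate
6 | O-(chlorozirconocenyl) hemiaminal of 5 | CCN(CC)C(O[Zr](Cl)(C1C=CC=C1)C1C=CC=C1)c1cc(C)cc(OC)c1COC | intermediate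
7 | 3-methoxy-2-(methoxymethyl)-5-methylbenzaldehyde | COCc1c(OC)cc(C)cc1C=O | intermediate
8 | 1-bromo-3,5-dimethoxybenzene | COc1cc(Br)cc(OC)c1 | starting material
9 | tert-butyl (S)-4-methyl-1,2,3-oxathiazolidine-3-carboxylate 2,2-dioxide | C[C@H]1COS(=O)(=O)N1C(=O)OC(C)(C)C | starting material
10 | 3,5-dimethoxyphenylmagnesium bromide | COc1cc([Mg]Br)cc(OC)c1 | intermediate
11 | bromomagnesium (S)-N-Boc-N-[1-(3,5-dimethoxyphenyl)propan-2-yl]sulfamate | COc1cc(C[C@H](C)N(C(=O)OC(C)(C)C)S(=O)(=O)O[Mg]Br)cc(OC)c1 | intermediate
12 | tert-butyl (S)-[1-(3,5-dimethoxyphenyl)propan-2-yl]carbamate | COc1cc(C[C@H](C)NC(=O)OC(C)(C)C)cc(OC)c1 | intermediate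
13 | (S)-1-(3,5-dimethoxyphenyl)propan-2-aminium chloride | COc1cc(C[C@H](C)[NH3+])cc(OC)c1.[Cl-] | intermediate
14 | (S)-6,8-dimethoxy-3-methyl-1,2,3,4-tetrahydroisoquinoline | COc1cc(OC)c2c(c1)C[C@H](C)NC2 | intermediate
15 | tert-butyl (S)-6,8-dimethoxy-3-methyl-3,4-dihydroisoquinoline-2(1H)-carboxylate | COc1cc(OC)c2c(c1)C[C@H](C)N(C(=O)OC(C)(C)C)C2 | intermediate
16 | tert-butyl (S)-5-bromo-6,8-dimethoxy-3-methyl-3,4-dihydroisoquinoline-2(1H)-carboxylate | COc1cc(OC)c2c(c1Br)C[C@H](C)N(C(=O)OC(C)(C)C)C2 | intermediate
17 | tert-butyl (S)-5-lithio-6,8-dimethoxy-3-methyl-3,4-dihydroisoquinoline-2(1H)-carboxylate | COc1cc(OC)c2c(c1[Li])C[C@H](C)N(C(=O)OC(C)(C)C)C2 | intermediate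
18 | diaryl carbinol, (S) at C3, both carbinol epimers | COCc1c(OC)cc(C)cc1C(O)c1c(OC)cc(OC)c2c1C[C@H](C)N(C(=O)OC(C)(C)C)C2 | intermediate
19 | diaryl ketone with ortho CH2OMe group, (S) at C3, N-Boc | COCc1c(OC)cc(C)cc1C(=O)c1c(OC)cc(OC)c2c1C[C@H](C)N(C(=O)OC(C)(C)C)C2 | intermediate
20 | (E)-1,2-bis(phenylsulfonyl)ethene | O=S(=O)(/C=C/S(=O)(=O)c1ccccc1)c1ccccc1 | starting material
21 | hydroxy-o-quinodimethane (photoenol of 19, held on titanium) | COC=C1C(OC)=CC(C)=CC1=C(O)c1c(OC)cc(OC)c2c1C[C@H](C)N(C(=O)OC(C)(C)C)C2 | intermediate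
22 | tetralol cycloadduct, (S) at C3, mixture at C1'–C4' | COC1C(S(=O)(=O)c2ccccc2)C(S(=O)(=O)c2ccccc2)C(O)(c2c(OC)cc(OC)c3c2C[C@H](C)N(C(=O)OC(C)(C)C)C3)c2cc(C)cc(OC)c12 | intermediate
23 | 1,4-dihydronaphthalen-1-ol, (S) at C3, mixture at C1'/C4' | COC1C=CC(O)(c2c(OC)cc(OC)c3c2C[C@H](C)N(C(=O)OC(C)(C)C)C3)c2cc(C)cc(OC)c12 | intermediate
24 | tert-butyl (S)-5-(4,5-dimethoxy-7-methylnaphthalen-1-yl)-6,8-dimethoxy-3-methyl-3,4-dihydroisoquinoline-2(1H)-carboxylate | COc1ccc(-c2c(OC)cc(OC)c3c2C[C@H](C)N(C(=O)OC(C)(C)C)C3)c2cc(C)cc(OC)c12 | intermediate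
25 | (S)-5-(4,5-dimethoxy-7-methylnaphthalen-1-yl)-6,8-dimethoxy-3-methyl-1,2,3,4-tetrahydroisoquinoline | COc1cc(OC)c(-c2ccc(OC)c3c(OC)cc(C)cc23)c2c1CN[C@@H](C)C2 | target

Total step count: 12.
Longest linear sequence: 9 steps (steps 4–12, from 8 and 9). The benzaldehyde branch (steps 1–3) joins at step 8.

**Steps most likely to fail**

**Step 10.**
- What may go wrong:
  - The excited state may decay by charge transfer from the dimethoxyaryl ring.
  - Hydrogen abstraction may stray to C4 or C3.
  - Cycloaddition at the fully substituted, aryl-shielded C1' terminus may be too slow, so that the dienol only reverts.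
  - The dienophile may be consumed by alkoxide addition or by radical addition–fragmentation.
- Fallback: a thermal isobenzofuran Diels–Alder reaction that needs no light. It sets out from 3 (through 4) and 16 (through 17) and comes back at 24. Lithio amide 4 is quenched with paraformaldehyde to give the hydroxymethyl amide F1, which lactonises with TsOH in hot toluene to the phthalide F2. Aryllithium 17 adds once to F2 at −78 °C to give the lactol F3. Catalytic AcOH in toluene at 80 °C dehydrates F3 to the 1-arylisobenzofuran F4, a persistent and very reactive diene that is trapped in situ by 20 as the oxygen-bridged adduct F5. Na(Hg)/NaH2PO4 removes both sulfonyl groups to give the 1,4-epoxy-1,4-dihydronaphthalene F6. Catalytic TsOH in CH2Cl2 at 0 °C opens the bridge at the tertiary C1'–O bond, and loss of H4' gives the naphthol F7. MeI/K2CO3 in acetone converts F7 into 24, which then enters step 12.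

**Step 11.**
- What may go wrong: methoxide generated at the amalgam surface may deprotonate the acidic C2'–H or C3'–H. This would start E1cB loss of a single sulfinate or of the C4' methoxide before electron transfer takes place.
- Fallback: fluoride-triggered instead of reductive unmasking. It sets out from 19 and comes back at 23. The photocycloaddition is run with commercial (E)-2-(trimethylsilyl)vinyl phenyl sulfone in place of 20, giving the β-silyl sulfone adduct F8 in either orientation. TBAF in THF at rt then attacks silicon and benzenesulfinate leaves in the known fluoride-induced 1,2-elimination, which needs neither reductant nor strong base.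

**Step 8.**
- What may go wrong: proton transfer from C1–H or attack on the carbamate may compete during the exchange, and addition of the doubly ortho-substituted aryllithium may be sluggish.
- Fallback: palladium-catalysed acylation of a non-basic arylzinc. It sets out from 7 and 17 and comes back at 19, so step 9 is skipped. Pinnick oxidation of 7 (NaClO2, NaH2PO4, 2-methyl-2-butene) gives the benzoic acid F9. (COCl)2 with cat. DMF at 0 °C gives the acid chloride F10, which is used at once. Aryllithium 17 is transmetalated with ZnCl2 at −78 °C to the arylzinc chloride F11. Negishi acylation of F10 with F11 under Pd(PPh3)4 in THF gives ketone 19.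

**Further compounds**

F1 | step 10 | N,N-diethyl-2-(hydroxymethyl)-3-methoxy-5-methylbenzamide | CCN(CC)C(=O)c1cc(C)cc(OC)c1CO
F2 | step 10 | 4-methoxy-6-methylisobenzofuran-1(3H)-one | COc1cc(C)cc2c1COC2=O
F3 | step 10 | 1-aryl-4-methoxy-6-methyl-1,3-dihydroisobenzofuran-1-ol (aryl = N-Boc isoquinolin-5-yl unit, S at C3) | COc1cc(C)cc2c1COC2(O)c1c(OC)cc(OC)c2c1C[C@H](C)N(C(=O)OC(C)(C)C)C2
F4 | step 10 | 1-aryl-4-methoxy-6-methylisobenzofuran, (S) at C3 | COc1cc(C)cc2c1coc2-c1c(OC)cc(OC)c2c1C[C@H](C)N(C(=O)OC(C)(C)C)C2
F5 | step 10 | 1-aryl-1,4-epoxy-2,3-bis(phenylsulfonyl)-1,2,3,4-tetrahydronaphthalene adduct, (S) at C3 | COc1cc(C)cc2c1C1OC2(c2c(OC)cc(OC)c3c2C[C@H](C)N(C(=O)OC(C)(C)C)C3)C(S(=O)(=O)c2ccccc2)C1S(=O)(=O)c1ccccc1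
F6 | step 10 | 1-aryl-1,4-epoxy-1,4-dihydronaphthalene, (S) at C3 | COc1cc(C)cc2c1C1OC2(c2c(OC)cc(OC)c3c2C[C@H](C)N(C(=O)OC(C)(C)C)C3)C=C1
F7 | step 10 | tert-butyl (S)-5-(4-hydroxy-5-methoxy-7-methylnaphthalen-1-yl)-6,8-dimethoxy-3-methyl-3,4-dihydroisoquinoline-2(1H)-carboxylate | COc1cc(C)cc2c(-c3c(OC)cc(OC)c4c3C[C@H](C)N(C(=O)OC(C)(C)C)C4)ccc(O)c12
F8 | step 11 | tetralol adduct with C2' phenylsulfonyl and C3' trimethylsilyl groups, (S) at C3 | COC1C([Si](C)(C)C)C(S(=O)(=O)c2ccccc2)C(O)(c2c(OC)cc(OC)c3c2C[C@H](C)N(C(=O)OC(C)(C)C)C3)c2cc(C)cc(OC)c12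
F9 | step 8 | 3-methoxy-2-(methoxymethyl)-5-methylbenzoic acid | COCc1c(OC)cc(C)cc1C(=O)O
F10 | step 8 | 3-methoxy-2-(methoxymethyl)-5-methylbenzoyl chloride | COCc1c(OC)cc(C)cc1C(=O)Cl
F11 | step 8 | (S)-N-Boc-6,8-dimethoxy-3-methyltetrahydroisoquinolin-5-ylzinc chloride | COc1cc(OC)c2c(c1[Zn]Cl)C[C@H](C)N(C(=O)OC(C)(C)C)C2
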